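**Retrosynthetic overview**
1. Target ⇐ propargylic alcohol: the E‑CH=CH–C(OH) unit comes last, from hydroxyl‑directed trans‑hydroalumination of an alkyne that serves as an acid‑proof mask for the tertiary allylic alcohol.
2. Chroman (pyran ring B, the only ring made) ⇐ open hydroquinone, by an enantioselective tocopherol‑cyclase‑type protonative closure; a synthetic chiral acid is used because the 2S centre is the mirror image of the one the cyclase makes.
3. Hydroquinone ⇐ 2,3‑dimethylhydroquinone + C45 allylic alcohol (Friedel–Crafts prenyl transfer, as in the quinol prenyltransferase step).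
4. C45 chain ⇐ three C15 units: (S)‑dehydronerolidol (Sharpless epoxidation of farnesol, epoxy chloride → alkyne) and two molecules of 12‑bromofarnesyl acetate, joined by Cu alkyne–allyl coupling and by sulfone alkylation/desulfonylation.
5. Ring order: aromatic ring A is bought; ring B is closed in the penultimate step.

Assumptions: the SMILES is read as 2S at the chroman carbon and 24S at the carbinol carbon, all stereodefined chain alkenes E; the hand of the acid that gives 2S in step 11 is chosen by a farnesylhydroquinone model closure.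

**Route**

Step 1
Reactants: 1 (2E,6E)-farnesol
Product: 2 (2S,3S)-2,3-epoxyfarnesol
Conditions: Ti(OiPr)4 (5 mol %), L-(+)-diethyl tartrate (7 mol %), t-BuOOH (2 equiv), 4 Å MS, CH2Cl2, −20 °C
Reagents that add atoms: tert-butyl hydroperoxide, CC(C)(C)OO
Why: Katsuki–Sharpless asymmetric epoxidation acts only on the allylic-alcohol alkene and with L-(+)-tartrate gives the 2S,3S epoxide (about 95% ee), which fixes the later carbinol carbon as S.

Step 2
Reactants: 2 (2S,3S)-2,3-epoxyfarnesol
Product: 3 (2R,3S)-2-(chloromethyl)-3-[(3E)-4,8-dimethylnona-3,7-dien-1-yl]-3-methyloxirane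
Conditions: PPh3, CCl4, NaHCO3, reflux
Reagents that add atoms: carbon tetrachloride, ClC(Cl)(Cl)Cl
Why: Appel chlorination replaces the primary OH under near-neutral conditions that leave the trisubstituted epoxide and both stereocentres untouched (C2 is now called R only because CH2Cl outranks C3).

Step 3
Reactants: 3 (2R,3S)-epoxy chloride
Product: 5 (S)-dehydronerolidol (3S,6E)-3,7,11-trimethyldodeca-6,10-dien-1-yn-3-ol, via chlorovinyl carbinol 4 (not isolated)
Conditions: n-BuLi (3.3 equiv), THF, −40 °C
Reagents that add atoms: none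
Why: Takano–Yadav epoxy chloride fragmentation: base-induced β-elimination opens the epoxide to the chlorovinyl alkoxide and a second loss of HCl gives the terminal alkyne, the C–O bond at the quaternary carbon never being broken, so S is kept.

Step 4
Reactants: 6 (2E,6E)-farnesyl acetate
Product: 7 (2E,6E,10E)-12-hydroxy-3,7,11-trimethyldodeca-2,6,10-trien-1-yl acetate
Conditions: SeO2 (0.3 equiv), salicylic acid (0.1 equiv), t-BuOOH (3 equiv), CH2Cl2, 0 °C to rt
Reagents that add atoms: tert-butyl hydroperoxide, CC(C)(C)OO (oxygen passed on through SeO2, O=[Se]=O)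
Why: Sharpless SeO2/t-BuOOH allylic oxidation (ene reaction then [2,3]-shift) hydroxylates the E-methyl of the terminal, most electron-rich alkene, the 2,3-alkene being deactivated by the allylic acetate.

Step 5
Reactants: 7 (2E,6E,10E)-12-hydroxyfarnesyl acetate
Product: 8 (2E,6E,10E)-12-bromo-3,7,11-trimethyldodeca-2,6,10-trien-1-yl acetate
Conditions: CBr4, PPh3, CH2Cl2, 0 °C
Reagents that add atoms: carbon tetrabromide, BrC(Br)(Br)Br
Why: Appel bromination of the primary allylic alcohol goes by SN2 displacement of the oxyphosphonium, keeping the 10E geometry and the acetate.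

Step 6
Reactants: 5 (S)-dehydronerolidol; 8 (2E,6E,10E)-12-bromofarnesyl acetate
Product: 10 C30 enyne diol (2E,6E,10E,15S,18E)-3,7,11,15,19,23-hexamethyltetracosa-2,6,10,18,22-pentaen-13-yne-1,15-diol, via enyne acetate 9 (not isolated)
Conditions: CuI (20 mol %), Bu4NI (10 mol %), K2CO3, DMF, rt; then MeOH, rt
Reagents that add atoms: none
Why: Cu-catalysed alkyne–allyl halide coupling: the copper acetylide displaces the primary bromide at the unhindered CH2 with retention of the E-alkene to give the skipped enyne, and the carbonate already present then removes the acetate by transesterification in methanol; the S carbinol is untouched.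

Step 7
Reactants: 10 C30 enyne diol
Product: 12 C30 allylic sulfone (2E,6E,10E,15S,18E)-3,7,11,15,19,23-hexamethyl-1-(phenylsulfonyl)tetracosa-2,6,10,18,22-pentaen-13-yn-15-ol, via allylic chloride 11 (not isolated)
Conditions: MsCl, s-collidine, LiCl, DMF, 0 °C; then PhSO2Na, rt
Reagents that add atoms: sodium benzenesulfinate, [Na+].[O-]S(=O)c1ccccc1
Why: Collington–Meyers chlorination (mesylate then chloride) takes only the primary allylic OH and not the hindered tertiary propargylic one, and SN2 S-alkylation of sulfinate by the allylic chloride gives the E-allylic sulfone without transposition.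

Step 8
Reactants: 12 C30 allylic sulfone; 8 (2E,6E,10E)-12-bromofarnesyl acetate
Product: 13 C45 sulfone acetate (2E,6E,10E,14E,18E,22E,27S,30E)-27-hydroxy-3,7,11,15,19,23,27,31,35-nonamethyl-13-(phenylsulfonyl)hexatriaconta-2,6,10,14,18,22,30,34-octaen-25-yn-1-yl acetate (C13 epimers)
Conditions: n-BuLi (2.1 equiv), THF–DMPU, −78 °C; then 8, −78 to −40 °C
Reagents that add atoms: none
Why: Biellmann-type head-to-tail coupling: the alkoxide/α-sulfonyl dianion of 12 alkylates the allylic bromide by SN2 at −78 °C faster than it attacks the acetate, all E-alkenes being retained (the sulfone-bearing carbon forms as an epimer mixture and is erased in step 9).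

Step 9
Reactants: 13 C45 sulfone acetate
Product: 15 C45 enyne diol (2E,6E,10E,14E,18E,22E,27S,30E)-3,7,11,15,19,23,27,31,35-nonamethylhexatriaconta-2,6,10,14,18,22,30,34-octaen-25-yne-1,27-diol, via sulfonyl diol 14 (not isolated)
Conditions: LiBHEt3 (6 equiv), THF, 0 °C, 30 min; then PdCl2(dppp) (5 mol %, dppp = Ph2P(CH2)3PPh2), 0 °C to rt
Reagents that add atoms: none
Why: LiBHEt3 first cleaves the acetate (so no allylic ester is left for palladium to ionise), then palladium-catalysed reductive desulfonylation delivers hydride to the less substituted terminus of the π-allyl, keeping the trisubstituted E-alkene in place; the alkyne and the propargylic alkoxide are not touched.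

Step 10
Reactants: 15 C45 enyne diol; 16 2,3-dimethylhydroquinone
Product: 17 hydroquinone 2-[(2E,6E,10E,14E,18E,22E,27S,30E)-27-hydroxy-3,7,11,15,19,23,27,31,35-nonamethylhexatriaconta-2,6,10,14,18,22,30,34-octaen-25-yn-1-yl]-5,6-dimethylbenzene-1,4-diol
Conditions: 16 (4 equiv), BF3·OEt2 (0.5 equiv), dioxane, rt, N2
Reagents that add atoms: none
Why: Friedel–Crafts allylation: BF3 ionises only the prenyl-type primary allylic alcohol (an α-alkynyl group destabilises the cation, so the tertiary propargylic alcohol resists ionisation) and the hydroquinone is C-alkylated at its single type of free position through the unhindered allyl terminus, mainly with retention of E geometry.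

Step 11
Reactants: 17 hydroquinone
Product: 18 chromanol enyne (2S)-2-[(3E,7E,11E,15E,19E,24S,27E)-24-hydroxy-4,8,12,16,20,24,28,32-octamethyltritriaconta-3,7,11,15,19,27,31-heptaen-22-yn-1-yl]-2,7,8-trimethylchroman-6-ol
Conditions: imidodiphosphorimidate acid HN[P(=NSO2CF3)(O2C20H10Ar2)]2, Ar = 3,5-(CF3)2C6H3 (5 mol %, whichever enantiomer leads to the 2S chroman), cyclohexane, 40 °C, N2
Reagents that add atoms: none
Why: Proposed new method: the confined chiral acid hydrogen-bonds the phenol OH ortho to the chain and passes its proton to side-chain C2 while that oxygen bonds to C3 in a concerted, asynchronous Markovnikov 6-endo hydroalkoxylation (the tocopherol-cyclase mechanism), so only the phenol-tethered alkene reacts in non-ionising cyclohexane while the seven remote alkenes, the alkyne and the propargylic alcohol are left alone, and the chiral pocket selects the alkene face that gives the 2S quaternary centre; the closest known reaction types are imidodiphosphorimidate-catalysed asymmetric intramolecular hydroalkoxylation of unactivated alkenes and the racemic acid-catalysed chroman closure of prenylated hydroquinones.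

Step 12
Reactants: 18 chromanol enyne
Product: 19 target (2S)-2-[(3E,7E,11E,15E,19E,22E,24S,27E)-24-hydroxy-4,8,12,16,20,24,28,32-octamethyltritriaconta-3,7,11,15,19,22,27,31-octaen-1-yl]-2,7,8-trimethylchroman-6-ol
Conditions: NaAlH2(OCH2CH2OMe)2 (Red-Al, 5 equiv), THF, 0 to 40 °C
Reagents that add atoms: none
Why: Hydroxyl-directed trans-hydroalumination of the propargylic alkoxide (Red-Al reduction) gives the E-allylic alcohol on protonolysis, while isolated alkenes, the aryl ether and both stereocentres are inert.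

**Compound list**

1 | (2E,6E)-farnesol | CC(C)=CCC/C(C)=C/CC/C(C)=C/CO | starting material
2 | (2S,3S)-2,3-epoxyfarnesol, [(2S,3S)-3-[(3E)-4,8-dimethylnona-3,7-dien-1-yl]-3-methyloxiran-2-yl]methanol | CC(C)=CCC/C(C)=C/CC[C@]1(C)O[C@H]1CO | intermediate
3 | (2R,3S)-2-(chloromethyl)-3-[(3E)-4,8-dimethylnona-3,7-dien-1-yl]-3-methyloxirane | CC(C)=CCC/C(C)=C/CC[C@]1(C)O[C@H]1CCl | intermediate
4 | chlorovinyl carbinol, (3S,6E)-1-chloro-3,7,11-trimethyldodeca-1,6,10-trien-3-ol (C1=C2 E/Z mixture, lithium alkoxide in the flask) | CC(C)=CCC/C(C)=C/CC[C@](C)(O)C=CCl | intermediate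
5 | (S)-dehydronerolidol, (3S,6E)-3,7,11-trimethyldodeca-6,10-dien-1-yn-3-ol | CC(C)=CCC/C(C)=C/CC[C@](C)(O)C#C | intermediate
6 | (2E,6E)-farnesyl acetate | CC(C)=CCC/C(C)=C/CC/C(C)=C/COC(C)=O | starting material
7 | (2E,6E,10E)-12-hydroxy-3,7,11-trimethyldodeca-2,6,10-trien-1-yl acetate | OC/C(C)=C/CC/C(C)=C/CC/C(C)=C/COC(C)=O | intermediate
8 | (2E,6E,10E)-12-bromo-3,7,11-trimethyldodeca-2,6,10-trien-1-yl acetate | BrC/C(C)=C/CC/C(C)=C/CC/C(C)=C/COC(C)=O | intermediate
9 | enyne acetate, (2E,6E,10E,15S,18E)-15-hydroxy-3,7,11,15,19,23-hexamethyltetracosa-2,6,10,18,22-pentaen-13-yn-1-yl acetate | CC(C)=CCC/C(C)=C/CC[C@](C)(O)C#CC/C(C)=C/CC/C(C)=C/CC/C(C)=C/COC(C)=O | intermediate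
10 | C30 enyne diol, (2E,6E,10E,15S,18E)-3,7,11,15,19,23-hexamethyltetracosa-2,6,10,18,22-pentaen-13-yne-1,15-diol | CC(C)=CCC/C(C)=C/CC[C@](C)(O)C#CC/C(C)=C/CC/C(C)=C/CC/C(C)=C/CO | intermediate
11 | allylic chloride, (2E,6E,10E,15S,18E)-1-chloro-3,7,11,15,19,23-hexamethyltetracosa-2,6,10,18,22-pentaen-13-yn-15-ol | CC(C)=CCC/C(C)=C/CC[C@](C)(O)C#CC/C(C)=C/CC/C(C)=C/CC/C(C)=C/CCl | intermediate
12 | C30 allylic sulfone, (2E,6E,10E,15S,18E)-3,7,11,15,19,23-hexamethyl-1-(phenylsulfonyl)tetracosa-2,6,10,18,22-pentaen-13-yn-15-ol | CC(C)=CCC/C(C)=C/CC[C@](C)(O)C#CC/C(C)=C/CC/C(C)=C/CC/C(C)=C/CS(=O)(=O)c1ccccc1 | intermediate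
13 | C45 sulfone acetate, (2E,6E,10E,14E,18E,22E,27S,30E)-27-hydroxy-3,7,11,15,19,23,27,31,35-nonamethyl-13-(phenylsulfonyl)hexatriaconta-2,6,10,14,18,22,30,34-octaen-25-yn-1-yl acetate (C13 epimers) | CC(C)=CCC/C(C)=C/CC[C@](C)(O)C#CC/C(C)=C/CC/C(C)=C/CC/C(C)=C/C(C/C(C)=C/CC/C(C)=C/CC/C(C)=C/COC(C)=O)S(=O)(=O)c1ccccc1 | intermediate
14 | sulfonyl diol, the 1,27-diol corresponding to 13 (C13 epimers) | CC(C)=CCC/C(C)=C/CC[C@](C)(O)C#CC/C(C)=C/CC/C(C)=C/CC/C(C)=C/C(C/C(C)=C/CC/C(C)=C/CC/C(C)=C/CO)S(=O)(=O)c1ccccc1 | intermediate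
15 | C45 enyne diol, (2E,6E,10E,14E,18E,22E,27S,30E)-3,7,11,15,19,23,27,31,35-nonamethylhexatriaconta-2,6,10,14,18,22,30,34-octaen-25-yne-1,27-diol | CC(C)=CCC/C(C)=C/CC[C@](C)(O)C#CC/C(C)=C/CC/C(C)=C/CC/C(C)=C/CC/C(C)=C/CC/C(C)=C/CC/C(C)=C/CO | intermediate
16 | 2,3-dimethylhydroquinone (2,3-dimethylbenzene-1,4-diol) | Cc1c(C)c(O)ccc1O | starting material
17 | hydroquinone, 2-[(2E,6E,10E,14E,18E,22E,27S,30E)-27-hydroxy-3,7,11,15,19,23,27,31,35-nonamethylhexatriaconta-2,6,10,14,18,22,30,34-octaen-25-yn-1-yl]-5,6-dimethylbenzene-1,4-diol | CC(C)=CCC/C(C)=C/CC[C@](C)(O)C#CC/C(C)=C/CC/C(C)=C/CC/C(C)=C/CC/C(C)=C/CC/C(C)=C/CC/C(C)=C/Cc1cc(O)c(C)c(C)c1O | intermediate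
18 | chromanol enyne, (2S)-2-[(3E,7E,11E,15E,19E,24S,27E)-24-hydroxy-4,8,12,16,20,24,28,32-octamethyltritriaconta-3,7,11,15,19,27,31-heptaen-22-yn-1-yl]-2,7,8-trimethylchroman-6-ol | CC(C)=CCC/C(C)=C/CC[C@](C)(O)C#CC/C(C)=C/CC/C(C)=C/CC/C(C)=C/CC/C(C)=C/CC/C(C)=C/CC[C@@]1(C)CCc2cc(O)c(C)c(C)c2O1 | intermediate
19 | CNP0323443.2, (2S)-2-[(3E,7E,11E,15E,19E,22E,24S,27E)-24-hydroxy-4,8,12,16,20,24,28,32-octamethyltritriaconta-3,7,11,15,19,22,27,31-octaen-1-yl]-2,7,8-trimethylchroman-6-ol | CC(C)=CCC/C(C)=C/CC[C@](C)(O)/C=C/C/C(C)=C/CC/C(C)=C/CC/C(C)=C/CC/C(C)=C/CC/C(C)=C/CC[C@@]1(C)CCc2cc(O)c(C)c(C)c2O1 | target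

**Step count and risk**

Total: 12 steps (steps 3, 6, 7 and 9 each run through one non-isolated intermediate; bromide 8 from steps 4–5 is used twice). Longest linear sequence: 10 steps (1, 2, 3, 6, 7, 8, 9, 10, 11, 12 from farnesol).

Step 11 is the most likely to fail. The catalytic asymmetric closure has no precedent on a polyprenyl hydroquinone: the acid might protonate a remote alkene or give low enantioselectivity, and any 2Z isomer carried from step 10 would erode the selectivity. The fallback sets out from 17: a catalytic amount of p-TsOH in toluene at room temperature closes the ring without facial control (well known for prenylated hydroquinones) and gives 18 together with the 2R epimer F1 in about equal amounts. The two epimers, which do not separate on silica because the centres are remote, are resolved by preparative HPLC on a cellulose tris(3,5-dimethylphenylcarbamate) phase. The route is rejoined at 18.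

Step 10 is the second risk. Late-stage Friedel–Crafts allylation typically gives 30–50% yield and may bring partial E/Z scrambling of the allyl cation, dialkylation, O-alkylation or premature racemic ring closure; the minor 2Z isomer would have to be removed on AgNO3-impregnated silica. The fallback sets out from 15: MsCl, LiCl and s-collidine in DMF give the allylic chloride F2, and Bu3SnLi (2.2 equiv, THF, −78 °C) converts it by SN2 into the allyl tributylstannane F3. F3 is then added to 2,3-dimethyl-1,4-benzoquinone with BF3·OEt2 in CH2Cl2 at −78 °C (quinone allylation with an allylstannane, which keeps the E geometry), and a Na2S2O4 wash returns any quinone to the quinol. The route is rejoined at 17.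

Step 9 is the third risk. The palladium hydride may partly reduce the skipped enyne or deliver hydride with some allylic transposition. The fallback sets out from 13: K2CO3 in MeOH gives 14, now isolated. Alkylation of 16 with 14 under the conditions of step 10 gives the sulfonyl hydroquinone F4, and the imidodiphosphorimidate acid of step 11 closes it to the sulfonyl chromanol F5. Lithium in EtNH2/THF at −78 °C then removes the sulfonyl group and reduces the alkyne to the E-alkene in one dissolving-metal operation. This arrives directly at 19, so steps 10–12 are replaced.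

**Further compounds**

F1 | step 11 | (2R)-epimer of 18, (2R)-2-[(3E,7E,11E,15E,19E,24S,27E)-24-hydroxy-4,8,12,16,20,24,28,32-octamethyltritriaconta-3,7,11,15,19,27,31-heptaen-22-yn-1-yl]-2,7,8-trimethylchroman-6-ol | CC(C)=CCC/C(C)=C/CC[C@](C)(O)C#CC/C(C)=C/CC/C(C)=C/CC/C(C)=C/CC/C(C)=C/CC/C(C)=C/CC[C@]1(C)CCc2cc(O)c(C)c(C)c2O1
F2 | step 10 | C45 allylic chloride, 15 with the C1 hydroxyl replaced by Cl (27S, all-E) | CC(C)=CCC/C(C)=C/CC[C@](C)(O)C#CC/C(C)=C/CC/C(C)=C/CC/C(C)=C/CC/C(C)=C/CC/C(C)=C/CC/C(C)=C/CCl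
F3 | step 10 | C45 allyl tributylstannane, 15 with the C1 hydroxyl replaced by SnBu3 (27S, all-E) | CC(C)=CCC/C(C)=C/CC[C@](C)(O)C#CC/C(C)=C/CC/C(C)=C/CC/C(C)=C/CC/C(C)=C/CC/C(C)=C/CC/C(C)=C/C[Sn](CCCC)(CCCC)CCCC
F4 | step 9 | sulfonyl hydroquinone, 17 carrying PhSO2 at chain C13 (C13 epimers) | CC(C)=CCC/C(C)=C/CC[C@](C)(O)C#CC/C(C)=C/CC/C(C)=C/CC/C(C)=C/C(C/C(C)=C/CC/C(C)=C/CC/C(C)=C/Cc1cc(O)c(C)c(C)c1O)S(=O)(=O)c1ccccc1
F5 | step 9 | sulfonyl chromanol, 18 carrying PhSO2 at side-chain C10 (2S, 24S, C10 epimers) | CC(C)=CCC/C(C)=C/CC[C@](C)(O)C#CC/C(C)=C/CC/C(C)=C/CC/C(C)=C/C(C/C(C)=C/CC/C(C)=C/CC[C@@]1(C)CCc2cc(O)c(C)c(C)c2O1)S(=O)(=O)c1ccccc1
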